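Start from the ratio c(incoming ligand)/c(starting complex), which counts the turnovers a charge can pay: 0.833 in dawn and 2.81 in dusk.

all flasks: starting complex 0.096 M

| run | incoming ligand | remark | time |
|---|---|---|---|
| dawn | 0.080 M | run made earlier |  |
| dusk | 0.27 M | run made earlier |  |
| eta | 0.115 M |  | 12 min |
| delta | 0.192 M |  | 12 min |
| alpha | 0.384 M |  | 12 min |

- dawn (time / min: complex with two exchanged / %, complex with one exchanged / %): 1.50: 10.3, 20.2; 3.00: 11.9, 18.1; 5.00: 11.2, 13.5; 6.00: 10.1, 13.9
- dusk (time / min: complex with two exchanged / %, complex with one exchanged / %): 1.50: 26.8, 24.4; 3.00: 28.3, 19.5; 5.00: 27.8, 17.7; 6.00: 29.4, 18.1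

(standard deviation of a reading: 1 percentage point)



- amount of complex with two exchanged at the end, in percent of the starting complex charged, for each flask in turn (eta, delta, alpha)

1. Take the main step: each incoming ligand exchanges once, and complex with two exchanged costs two. Delta's charge then pays for 100%.

2. Add the loss of complex with one exchanged. In dawn it goes from 20.2% at 1.50 min to 13.9% at 6.00 min, while complex with two exchanged reads 10.3% and 10.1%. Leave delta's number unchanged.

3. Add the unseen turnovers. At 6.00 min, the last reading, complex with one exchanged plus twice complex with two exchanged gives 0.341 turnovers per starting complex in dawn and 0.769 in dusk, below the ratios above. Stop counting the budget, and read the plateau yield on ligand, c(complex with two exchanged) at the plateau over c(incoming ligand) charged. With the four readings averaged, dawn gives 0.131 and dusk 0.0998.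

4. Draw a straight line for this yield against the charge, and multiply by each flask's ratio. My reckoning gives 15.0% for eta, 22.5% for delta and 32.6% for alpha, whose charge lies beyond dusk's.

5. Set beside it the forecast: 14.5%, 22% and 36%, made from stepwise constants, “so I read the plateaus as equilibrium”. It stands below my reckoning for eta and delta and above it for alpha.

6. Read the flasks: 15.7%, 23.1% and 34.3%. The forecast holds within the margin.

    starting complex + incoming ligand → leaving ligand + complex with one exchanged (k = 0.390 M⁻¹ s⁻¹)
    complex with one exchanged + incoming ligand → leaving ligand + complex with two exchanged (k = 0.780 M⁻¹ s⁻¹)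
    complex with two exchanged + incoming ligand → leaving ligand + complex with three exchanged (k = 0.0850 M⁻¹ s⁻¹)
    starting complex + complex with one exchanged → side product (k = 0.0270 M⁻¹ s⁻¹)
    2 incoming ligand → self-condensation product (k = 0.480 M⁻¹ s⁻¹)

Delta holds 23.1% of complex with two exchanged at 6.00 min, and the same at 12.0 min and 120 min, with incoming ligand, the limiting reagent, at 0%. Its plateau yield on ligand is 0.116, between the 0.131 read in dawn and the 0.0998 read in dusk, and alpha's is lower, 0.0857. The main reason for delta's shortfall is the self-condensation of incoming ligand: with that step taken away, delta gives 61.6% of complex with two exchanged instead of 23.1%.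

The numbers in the tables come from a simulation on assumed constants, noise included.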